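**Plan**

- Retrosynthesis: cut the butanoate C–O bond (back to shikonin 17), then the two phenol acetals and the silyl ether, then the C1–C2 bond of the quinone ring (naphthoquinone numbering; side-chain carbinol = C1'), then the aryl–acyl bond C4–C4a, then the side chain at its amide, prenyl and allyl bonds.
- Enabling feature: the quinone ring is an ene-1,4-dione, O=C1–C2=C3–C4=O, fused to the benzene ring at C4a/C8a. Its carbonyls in 1,4-relation across C2=C3 are what an acyl-anion equivalent at C1 (an aldehyde under carbene catalysis) gives on adding to C2 of an aryl ynone (C4=O, C3≡C2); both carbons are electrophilic by nature, so the union needs polarity reversal.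
- Forward order: the side chain is built first (allylation, silylation, cross-metathesis, Weinreb ynamide) and joined to the protected benzene ring at C4. The quinone ring is then closed at its final oxidation level, so no arene oxidation is needed. Deprotection and esterification finish the route.
- Stereochemistry: the single stereocenter C1' is set by a Brown allylation of 3-(trimethylsilyl)prop-2-ynal with the allylborane from (−)-α-pinene and is carried through unchanged.

Key step: step 8

Assumption: the allylborane derived from (−)-α-pinene attacks the alkynyl aldehyde with the same facial sense as it attacks aryl and alkyl aldehydes, so that the (R)-carbinol results.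

**Route**

Step 1
Reactants: 1 3-(trimethylsilyl)prop-2-ynal
Product: 3 (3R)-1-(trimethylsilyl)hex-5-en-1-yn-3-ol, via borinate ester 2 (not isolated)
Conditions: (+)-B-methoxydiisopinocampheylborane (the enantiomer made from (−)-α-pinene), allylmagnesium bromide, Et2O, 0 → 23 °C; then 1, −78 °C; then pH 7 phosphate buffer, MeOH, 30% H2O2, 0 → 23 °C
Reagents that add atoms: allylmagnesium bromide, C=CC[Mg]Br (its allyl group, passed on through the B-allylborane formed in the flask)
Why: Brown allylation through a closed chair (Zimmerman–Traxler) transition state, in which the isopinocampheyl groups from (−)-α-pinene should direct the allyl group to the aldehyde face that gives the (R)-carbinol, the alkynyl group taking the place that an aryl group takes in the aryl aldehyde cases.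

Step 2
Reactants: 3 (3R)-1-(trimethylsilyl)hex-5-en-1-yn-3-ol
Product: 4 tert-butyldimethyl{[(3R)-1-(trimethylsilyl)hex-5-en-1-yn-3-yl]oxy}silane
Conditions: TBSCl, imidazole, DMF, 23 °C
Reagents that add atoms: tert-butyldimethylsilyl chloride, CC(C)(C)[Si](C)(C)Cl
Why: Imidazole-promoted silylation of a secondary alcohol, which masks the hydroxyl for the organolithium steps without touching the stereocenter.

Step 3
Reactants: 4 tert-butyldimethyl{[(3R)-1-(trimethylsilyl)hex-5-en-1-yn-3-yl]oxy}silane
Product: 5 tert-butyldimethyl{[(3R)-6-methyl-1-(trimethylsilyl)hept-5-en-1-yn-3-yl]oxy}silane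
Conditions: second-generation Grubbs catalyst RuCl2(=CHPh)(PCy3)(H2IMes) (3 mol %), 2-methyl-2-butene/CH2Cl2, 40 °C
Reagents that add atoms: 2-methyl-2-butene, CC=C(C)C
Why: Olefin cross-metathesis of a terminal alkene with excess 2-methyl-2-butene is the standard way to a prenyl-type trisubstituted alkene, and the silyl-capped alkyne next to the bulky silyl ether should stay out of enyne metathesis.

Step 4
Reactants: 5 tert-butyldimethyl{[(3R)-6-methyl-1-(trimethylsilyl)hept-5-en-1-yn-3-yl]oxy}silane
Product: 6 tert-butyldimethyl{[(3R)-6-methylhept-5-en-1-yn-3-yl]oxy}silane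
Conditions: K2CO3, MeOH, 23 °C
Reagents that add atoms: none
Why: Methanolysis with K2CO3 is selective for the alkynyl C–Si bond and should leave the secondary silyl ether and the stereocenter untouched.

Step 5
Reactants: 6 tert-butyldimethyl{[(3R)-6-methylhept-5-en-1-yn-3-yl]oxy}silane
Product: 8 (4R)-4-(tert-butyldimethylsilyloxy)-N-methoxy-N,7-dimethyloct-6-en-2-ynamide, via lithium acetylide 7 (not isolated)
Conditions: n-BuLi, THF, −78 °C; then N-methoxy-N-methylcarbamoyl chloride, −78 → 0 °C
Reagents that add atoms: N-methoxy-N-methylcarbamoyl chloride, CON(C)C(Cl)=O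
Why: Deprotonation of the terminal alkyne and acylation of the lithium acetylide with the carbamoyl chloride gives the alkynyl Weinreb amide without disturbing the propargylic stereocenter.

Step 6
Reactants: 9 2,5-dihydroxybenzaldehyde
Product: 10 2,5-bis(methoxymethoxy)benzaldehyde
Conditions: MOMCl, i-Pr2NEt, CH2Cl2, 0 → 40 °C
Reagents that add atoms: chloromethyl methyl ether, COCCl
Why: Alkylation of both phenols (Williamson type) gives acetal ethers that direct ortho-lithiation and come off later under mild acid.

Step 7
Reactants: 10 2,5-bis(methoxymethoxy)benzaldehyde (in excess); 8 (4R)-4-(tert-butyldimethylsilyloxy)-N-methoxy-N,7-dimethyloct-6-en-2-ynamide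
Product: 14 3,6-bis(methoxymethoxy)-2-[(4R)-4-(tert-butyldimethylsilyloxy)-7-methyloct-6-en-2-ynoyl]benzaldehyde, via lithium amino alkoxide 11 (not isolated), via aryllithium 12 (not isolated), via tetrahedral adduct 13 (not isolated)
Conditions: LiN(Me)CH2CH2NMe2 (from N,N,N'-trimethylethylenediamine and n-BuLi), THF, −20 °C; n-BuLi (no excess over 10), −20 °C; then 8, −78 → −40 °C; inverse quench into cold 0.5 M aq. HCl, fast extraction
Reagents that add atoms: none
Why: Addition of the lithium amide masks the aldehyde as an α-amino alkoxide that, together with the neighbouring methoxymethoxy group, directs lithiation to the ring carbon between them (directed ortho-metalation), and the aryllithium then acylates once on the Weinreb amide (Weinreb ketone synthesis) because the chelated adduct holds until the acid quench, which also frees the aldehyde.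

Step 8
Reactants: 14 3,6-bis(methoxymethoxy)-2-[(4R)-4-(tert-butyldimethylsilyloxy)-7-methyloct-6-en-2-ynoyl]benzaldehyde
Product: 16 2-[(1R)-1-(tert-butyldimethylsilyloxy)-4-methylpent-3-en-1-yl]-5,8-bis(methoxymethoxy)naphthalene-1,4-dione, via Breslow enaminol 15 (not isolated)
Conditions: 2-(pentafluorophenyl)-6,7-dihydro-5H-pyrrolo[2,1-c][1,2,4]triazol-2-ium tetrafluoroborate (15 mol %), i-Pr2NEt (30 mol %), degassed toluene/t-BuOH (10:1, 0.02 M), 23 °C, argon, dark
Reagents that add atoms: none
Why: Proposed new method: the carbene adds to the aldehyde of 14 and a proton shift gives the enaminol 15 (Breslow intermediate), whose nucleophilic former aldehyde carbon attacks the alkyne carbon β to the ketone; protonation of the resulting vinyl anion at the α-carbon from outside the new ring (an anti addition, proton relayed by t-BuOH and the ammonium salt) and loss of the carbene from the alkoxide then give the ene-dione, so that the quinone ring of 16 appears at its final oxidation level without any oxidant. The closest known reaction type is the carbene-catalysed intramolecular Stetter reaction (hydroacylation) of activated alkynes that leads to chromanones and chromones, and the geometry of the closure is that of the base-induced 6-endo-dig ring closure of 2-hydroxyaryl ynones to chromones, in which an atom on the ring carbon ortho to the ynone reaches the same alkyne carbon. The six-membered quinone ring closes in the 6-endo-dig mode. No stereocenter is formed, and the existing one lies outside the reacting atoms; the weak base and the acidic, electron-poor triazolium salt are chosen so that its propargylic hydrogen is not removed. The step needs attack at the β-carbon (6-endo) and not at the α-carbon (5-exo, which would give an alkylidene indanedione), and it needs ring closure to outrun benzoin coupling and redox reaction of 15 with the quinone formed; the polarisation of the ynone and the two ortho substituents, which turn enaminol and ketone out of the ring plane so that the enaminol π lobe faces the alkyne, should secure the first, and the tether, high dilution, exclusion of air and a weakly reducing carbene the second.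

Step 9
Reactants: 16 2-[(1R)-1-(tert-butyldimethylsilyloxy)-4-methylpent-3-en-1-yl]-5,8-bis(methoxymethoxy)naphthalene-1,4-dione
Product: 17 shikonin, 5,8-dihydroxy-2-[(1R)-1-hydroxy-4-methylpent-3-en-1-yl]naphthalene-1,4-dione
Conditions: 2 M aq. HCl/THF/i-PrOH, 23 → 35 °C, argon, dark
Reagents that add atoms: none
Why: Acid hydrolysis of the two aryl methoxymethyl acetals, helped by the peri quinone carbonyls, and of the secondary silyl ether should free the naphthazarin without an oxidation step, while mild aqueous acid should leave the trisubstituted alkene and the carbinol configuration alone.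

Step 10
Reactants: 17 shikonin
Product: 18 butylshikonin, (1R)-1-(5,8-dihydroxy-1,4-dioxo-1,4-dihydronaphthalen-2-yl)-4-methylpent-3-en-1-yl butanoate
Conditions: butanoic acid, DCC, DMAP (cat.), CH2Cl2, 0 → 23 °C
Reagents that add atoms: butanoic acid, CCCC(=O)O
Why: Steglich esterification should acylate only the side-chain alcohol, because both phenols are held in strong hydrogen bonds to the quinone carbonyls and are poor nucleophiles, and it does not touch the C–O bond of the stereocenter, so the (R) configuration is kept.

**Compound list**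

1 | 3-(trimethylsilyl)prop-2-ynal | C[Si](C)(C)C#CC=O | starting material
2 | (3R)-1-(trimethylsilyl)hex-5-en-1-yn-3-yl diisopinocampheylborinate | C=CC[C@@H](OB([C@@H]1[C@@H](C)[C@@H]2C[C@H](C1)C2(C)C)[C@@H]1[C@@H](C)[C@@H]2C[C@H](C1)C2(C)C)C#C[Si](C)(C)C | intermediate
3 | (3R)-1-(trimethylsilyl)hex-5-en-1-yn-3-ol | C=CC[C@@H](O)C#C[Si](C)(C)C | intermediate
4 | tert-butyldimethyl{[(3R)-1-(trimethylsilyl)hex-5-en-1-yn-3-yl]oxy}silane | C=CC[C@@H](O[Si](C)(C)C(C)(C)C)C#C[Si](C)(C)C | intermediate
5 | tert-butyldimethyl{[(3R)-6-methyl-1-(trimethylsilyl)hept-5-en-1-yn-3-yl]oxy}silane | CC(C)=CC[C@@H](O[Si](C)(C)C(C)(C)C)C#C[Si](C)(C)C | intermediate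
6 | tert-butyldimethyl{[(3R)-6-methylhept-5-en-1-yn-3-yl]oxy}silane | CC(C)=CC[C@@H](O[Si](C)(C)C(C)(C)C)C#C | intermediate
7 | lithium acetylide of 6 | CC(C)=CC[C@@H](O[Si](C)(C)C(C)(C)C)C#C[Li] | intermediate
8 | (4R)-4-(tert-butyldimethylsilyloxy)-N-methoxy-N,7-dimethyloct-6-en-2-ynamide | CC(C)=CC[C@@H](O[Si](C)(C)C(C)(C)C)C#CC(=O)N(C)OC | intermediate
9 | 2,5-dihydroxybenzaldehyde | O=Cc1cc(O)ccc1O | starting material
10 | 2,5-bis(methoxymethoxy)benzaldehyde | COCOc1ccc(OCOC)c(C=O)c1 | intermediate
11 | lithium α-amino alkoxide of 10 (adduct of lithium N-[2-(dimethylamino)ethyl]-N-methylamide) | COCOc1ccc(OCOC)c(C(O[Li])N(C)CCN(C)C)c1 | intermediate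
12 | 6-lithio derivative of 11 (lithium on the ring carbon between the alkoxide-bearing carbon and the methoxymethoxy group) | COCOc1ccc(OCOC)c(C(O[Li])N(C)CCN(C)C)c1[Li] | intermediate
13 | tetrahedral adduct of 12 and 8 (dilithium dialkoxide) | COCOc1ccc(OCOC)c(C(O[Li])N(C)CCN(C)C)c1C(O[Li])(N(C)OC)C#C[C@@H](CC=C(C)C)O[Si](C)(C)C(C)(C)C | intermediate
14 | 3,6-bis(methoxymethoxy)-2-[(4R)-4-(tert-butyldimethylsilyloxy)-7-methyloct-6-en-2-ynoyl]benzaldehyde | CC(C)=CC[C@@H](O[Si](C)(C)C(C)(C)C)C#CC(=O)c1c(OCOC)ccc(OCOC)c1C=O | intermediate
15 | Breslow enaminol from 14 and the triazolylidene | OC(=C1N(c2c(F)c(F)c(F)c(F)c2F)N=C2CCCN12)c1c(OCOC)ccc(OCOC)c1C(=O)C#C[C@@H](CC=C(C)C)O[Si](C)(C)C(C)(C)C | intermediate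
16 | 2-[(1R)-1-(tert-butyldimethylsilyloxy)-4-methylpent-3-en-1-yl]-5,8-bis(methoxymethoxy)naphthalene-1,4-dione | CC(C)=CC[C@@H](O[Si](C)(C)C(C)(C)C)C1=CC(=O)c2c(OCOC)ccc(OCOC)c2C1=O | intermediate
17 | shikonin, 5,8-dihydroxy-2-[(1R)-1-hydroxy-4-methylpent-3-en-1-yl]naphthalene-1,4-dione | CC(C)=CC[C@@H](O)C1=CC(=O)c2c(O)ccc(O)c2C1=O | intermediate
18 | butylshikonin, (1R)-1-(5,8-dihydroxy-1,4-dioxo-1,4-dihydronaphthalen-2-yl)-4-methylpent-3-en-1-yl butanoate | CCCC(=O)O[C@H](CC=C(C)C)C1=CC(=O)c2c(O)ccc(O)c2C1=O | target

**Count and risks**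

Total step count: 10. Longest linear sequence: 9 steps (steps 1, 2, 3, 4, 5, 7, 8, 9, 10); step 6 is the one-step branch to the arene.

Steps most likely to fail:

1. Step 8 (proposed new method). The enaminol may not reach the alkyne carbon in the 6-endo sense (attack at the α-carbon, or no closure). Carbene and enaminol may also be used up by redox reaction or conjugate addition with the quinone as it forms. The fallback uses known chemistry, closes the same bond and sets out from 14. NaI in AcOH at 23 °C should add HI across the ynone in the anti sense and give the (Z)-β-iodo enone 2-[(2Z,4R)-4-(tert-butyldimethylsilyloxy)-3-iodo-7-methylocta-2,6-dienoyl]-3,6-bis(methoxymethoxy)benzaldehyde F1. An intramolecular Nozaki–Hiyama–Kishi reaction (CrCl2, catalytic NiCl2, DMF, 23 °C) should then join the vinyl carbon to the aldehyde carbon and give 4-hydroxy-3-[(1R)-1-(tert-butyldimethylsilyloxy)-4-methylpent-3-en-1-yl]-5,8-bis(methoxymethoxy)naphthalen-1(4H)-one F2 as a mixture of carbinol epimers. MnO2 in CH2Cl2 should oxidise this doubly activated carbinol, and the fallback comes back to the route at 16.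

2. Step 7. Lithiation of the masked aldehyde may be incomplete or misdirected, leftover butyllithium may attack the ynamide, and the amines set free at the quench may add to the ynone. The fallback reverses the roles, with the alkyne as nucleophile and the arene as electrophile, and sets out from 10 (with 6 as the second component, so that 8 is not needed). Condensation of 10 with N,N'-dimethylethylenediamine (toluene, MgSO4, no acid) should give the aminal 2-[2,5-bis(methoxymethoxy)phenyl]-1,3-dimethylimidazolidine F3. Directed ortho-lithiation (s-BuLi, TMEDA, THF, −78 °C) and DMF should give 2-(1,3-dimethylimidazolidin-2-yl)-3,6-bis(methoxymethoxy)benzaldehyde F4. Addition of lithium acetylide 7 (from 6 and n-BuLi) should give the propargylic alcohol (4R)-4-(tert-butyldimethylsilyloxy)-1-[2-(1,3-dimethylimidazolidin-2-yl)-3,6-bis(methoxymethoxy)phenyl]-7-methyloct-6-en-2-yn-1-ol F5 as both carbinol epimers. MnO2 should give the ynone (4R)-4-(tert-butyldimethylsilyloxy)-1-[2-(1,3-dimethylimidazolidin-2-yl)-3,6-bis(methoxymethoxy)phenyl]-7-methyloct-6-en-2-yn-1-one F6. Brief treatment with cold dilute aqueous acid should hydrolyse the aminal, and the fallback comes back to the route at 14.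

3. Step 9. The acid may close the side-chain hydroxyl onto the trisubstituted alkene, cause solvolysis at the carbinol carbon, or leave the cleavage incomplete. The fallback changes the order (ester first, phenols last, no aqueous acid) and sets out from 16. HF·pyridine in THF/pyridine at 0 °C should remove only the silyl group and give 2-[(1R)-1-hydroxy-4-methylpent-3-en-1-yl]-5,8-bis(methoxymethoxy)naphthalene-1,4-dione F7. Butanoic anhydride with DMAP and pyridine in CH2Cl2 should give (1R)-1-[5,8-bis(methoxymethoxy)-1,4-dioxo-1,4-dihydronaphthalen-2-yl]-4-methylpent-3-en-1-yl butanoate F8. MgBr2·OEt2 in CH2Cl2 (0 → 23 °C), which chelates between each acetal oxygen and its peri carbonyl, should remove both methoxymethyl groups, and the fallback comes back to the route at 18 without passing through 17.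

**Further compounds**

F1 | step 8 | 2-[(2Z,4R)-4-(tert-butyldimethylsilyloxy)-3-iodo-7-methylocta-2,6-dienoyl]-3,6-bis(methoxymethoxy)benzaldehyde | CC(C)=CC[C@@H](O[Si](C)(C)C(C)(C)C)/C(I)=C/C(=O)c1c(OCOC)ccc(OCOC)c1C=O
F2 | step 8 | 4-hydroxy-3-[(1R)-1-(tert-butyldimethylsilyloxy)-4-methylpent-3-en-1-yl]-5,8-bis(methoxymethoxy)naphthalen-1(4H)-one | CC(C)=CC[C@@H](O[Si](C)(C)C(C)(C)C)C1=CC(=O)c2c(OCOC)ccc(OCOC)c2C1O
F3 | step 7 | 2-[2,5-bis(methoxymethoxy)phenyl]-1,3-dimethylimidazolidine | COCOc1ccc(OCOC)c(C2N(C)CCN2C)c1
F4 | step 7 | 2-(1,3-dimethylimidazolidin-2-yl)-3,6-bis(methoxymethoxy)benzaldehyde | COCOc1ccc(OCOC)c(C2N(C)CCN2C)c1C=O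
F5 | step 7 | (4R)-4-(tert-butyldimethylsilyloxy)-1-[2-(1,3-dimethylimidazolidin-2-yl)-3,6-bis(methoxymethoxy)phenyl]-7-methyloct-6-en-2-yn-1-ol | COCOc1ccc(OCOC)c(C2N(C)CCN2C)c1C(O)C#C[C@@H](CC=C(C)C)O[Si](C)(C)C(C)(C)C
F6 | step 7 | (4R)-4-(tert-butyldimethylsilyloxy)-1-[2-(1,3-dimethylimidazolidin-2-yl)-3,6-bis(methoxymethoxy)phenyl]-7-methyloct-6-en-2-yn-1-one | COCOc1ccc(OCOC)c(C2N(C)CCN2C)c1C(=O)C#C[C@@H](CC=C(C)C)O[Si](C)(C)C(C)(C)C
F7 | step 9 | 2-[(1R)-1-hydroxy-4-methylpent-3-en-1-yl]-5,8-bis(methoxymethoxy)naphthalene-1,4-dione | CC(C)=CC[C@@H](O)C1=CC(=O)c2c(OCOC)ccc(OCOC)c2C1=O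
F8 | step 9 | (1R)-1-[5,8-bis(methoxymethoxy)-1,4-dioxo-1,4-dihydronaphthalen-2-yl]-4-methylpent-3-en-1-yl butanoate | CCCC(=O)O[C@H](CC=C(C)C)C1=CC(=O)c2c(OCOC)ccc(OCOC)c2C1=O
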